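## Structural features

The target is a tricyclic humulane-type sesquiterpenoid triester carrying two (Z)-2-methylbut-2-enoates (angelates) and one acetate. Its core is a bicyclo[3.1.1]hept-3-en-2-one (ring A: bridgehead C-1, ketone C-2, C-3=C-4 with the vinylic methyl on C-4, bridgehead C-5). The two one-carbon bridges, C-6 (quaternary, methyl) and C-7 (CH), form with C-1 and C-5 the central cyclobutane (ring B). C-6 and C-7 are joined, on the face of ring B remote from the enone, by the chain C-8(O-angeloyl)–C-9H2–C-10(OAc)–C-11(CH3)(C-12H2O-angeloyl), which closes the seven-membered ring C. There are seven stereocentres: C-1, C-5, C-6 and C-7 are contiguous on ring B and locked to one another by the cage; C-8, C-10 and C-11 sit on the bridge, with the C-8 and C-10 oxygens 1,3-anti, the acetate cis to the C-11 methyl, and the two quaternary centres C-6 and C-11 five bonds apart. Fragile groups are the angelates (Z to E with acid, base, nucleophilic catalysts or heat), the acetate flanked by other oxygens (acyl migration) and the strained cyclobutane next to the enone. The real difficulty is the 1,3-bridged cyclobutane with a quaternary corner and its correlation with the three bridge stereocentres. The feature exploited: ketone C-2 is bonded to C-1, which is bonded to C-6. Returning the C-1–C-6 bond to C-2 (a retro 1,2-shift) turns rings A and B into a norborn-2-ene with oxygen on bridgehead C-2 and C-6 as its one-carbon bridge, the Diels–Alder adduct of a 5,5-disubstituted 1-oxycyclopentadiene.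

## Logic of the disconnections

In one sentence: a fluoride-triggered semipinacol 1,2-shift of the one-carbon bridge of a Diels–Alder-derived 1-siloxynorbornene mesylate builds the cyclobutane and the enone of the cage together.

28 to 27, 26 and 25. The acetate C–O bond at C-10 is cut first (27), the C-10 oxygen is returned to its p-methoxybenzyl ether (26), then both angelate C–O bonds are cut (25). The reason is that the isomerisable esters should not meet fluoride, strong base or heat. The gain is that 25 carries only robust groups. The demand is an esterification of a hindered secondary and a neopentyl primary alcohol without Z/E isomerisation, and a C-10 protecting group orthogonal to silyl ethers.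

25 to 23 (through 24). This is the key disconnection. The C-1–C-6 bond of ring B is cut and C-6 is reattached to C-2; C-2 goes back from ketone to a bridgehead silyloxy carbon and C-1 regains an endo mesylate. The reason is that the cyclobutane and the enone, the two strained and sensitive elements, vanish together and leave a norbornene. The demand on the forward step is that the C-2–C-6 bond lies antiperiplanar to the C-1–O bond (endo sulfonate), that the bridgehead oxygen is freed as an alkoxide, and that no other bond or hydrogen is antiperiplanar to the leaving group.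

23 to 22 and 21. The C-1–O bond is traced to a C-1–B bond. This makes the oxygen the footprint of a dienophile substituent. The demand is oxidation with retention so that the endo orientation is kept.

21 to 20. The two norbornene σ-bonds C-5–C-7 and C-1–C-2 are cut in a retro-Diels–Alder sense. This opens the bicycle and ring C at once and leaves a monocyclic siloxycyclopentadiene tethered through C-6 to an (E)-alkenylboronate. Four stereocentres (C-1, C-2, C-5, C-7) are reduced to one (C-6) plus an alkene geometry. The demand is siloxy/boron "ortho" regiochemistry, a tether that can only reach one diene face, and a diene that cannot undergo 1,5-hydrogen shifts (C-6 is quaternary).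

20 to 19, 17, and 13 plus 16 (16 from 14). The O–Si bonds, the C-6–CH3 bond and the C-6–C-8 bond are cut. This divides the molecule into a commercial cyclopentenone and an open-chain aldehyde. The demand is 1,3-anti induction from C-10 in the aldol step and methylation anti to the new C-8 hydroxyl, so that C-8 and then C-6 are relayed from C-10.

13 to 12, 11 and 10. The C-7=C-1 double bond is cut to an aldehyde on C-11. The demand is an E-selective one-carbon boryl olefination of a neopentyl aldehyde.

10 to 9, 8, 7, 5, 4, and 1 plus 2. The two arms on C-11 are exchanged in oxidation level (the vinyl group becomes C-12, the hydroxymethyl group becomes C-7), then the C-10–C-11 bond is cut. A catalytic carbonyl tert-(hydroxy)prenylation sets C-10 and C-11 together from two commercial materials. It is the only step that uses an external chiral source; every later stereocentre is relayed. The demand is the anti diastereoselectivity of that coupling; the arm exchange is needed because the anti adduct carries the vinyl group where C-12 must be.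

## Other disconnections considered

Alternative 1: (the first that comes to mind for a cyclobutane in a humulane) cut C-1–C-7 and C-5–C-6 to the eleven-membered (E,Z,E)-trienone A1 and close ring B by a transannular enone–alkene [2+2] photocycloaddition. The chosen plan is preferred for three reasons. A1 needs a macrocyclisation with three stereocentres and three defined alkenes already in place. The required crossed mode competes with the parallel mode, which would give a bicyclo[3.2.0] isomer. The excited enone is expected to undergo E/Z isomerisation, which would erase the geometry that encodes C-1, C-5, C-6 and C-7, and the angelates would be present as further light-sensitive alkenes.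

Alternative 2: cut C-1–C-7 to the hydrobenzocycloheptenone mesylate A2 and close ring B by intramolecular alkylation of the kinetic α′-enolate. The displacement would have to occur at a secondary carbon next to quaternary C-11 while forming a four-membered ring, so elimination and γ-deprotonation of the enone are expected to compete. A2 already contains six stereocentres, including the cis ring fusion and an inverted leaving group, none of which is relayed by the cage. The step count would be no lower.

Alternative 3: insert nitrogen between C-1 and C-6 to the bridged pyrrolidine A3 and form the C-1–C-6 bond by nitrogen deletion (isodiazene, 1,4-biradical recombination), which would give 25. A3 is an aza-bicyclo[3.2.1]octenone carrying the same ring C and the same stereocentres, so nothing is simplified. Its α-amino ketone centre C-1 can epimerise, and the biradical can fragment or disproportionate in the strained cage instead of closing the cyclobutane.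

Key step: step 16

Remark (assumption): the carbonyl tert-(hydroxy)prenylation is taken to give the anti adduct (secondary hydroxyl anti to the new hydroxymethyl group) under ligand control, as is typical for this reaction class; the cage locants C-1 to C-12 are used for all later compounds.

## Route

Step 1
Reactants: 1 3-[(tert-butyldimethylsilyl)oxy]propan-1-ol; 2 2-methyl-2-vinyloxirane (isoprene monoxide, racemic)
Product: 4 (2R,3R)-5-[(tert-butyldimethylsilyl)oxy]-2-methyl-2-vinylpentane-1,3-diol, via aldehyde 3 (not isolated)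
Conditions: [Ir(cod)Cl]2 (2.5 mol%), Tol-BINAP (5 mol%, antipode giving 2R,3R), 4-cyano-3-nitrobenzoic acid (10 mol%), K3PO4 (5 mol%), THF, 60 °C
Reagents that add atoms: none
Why: Iridium-catalysed transfer-hydrogenative carbonyl allylation (tert-(hydroxy)prenylation): dehydrogenation of 1 gives 3 and an (E)-σ-allyliridium species from 2, which add through a closed Zimmerman–Traxler chair. The ligand should set the absolute sense and the chair the anti relationship, so the quaternary C-11 and the C-10 carbinol are formed together.

Step 2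
Reactants: 4 (2R,3R)-diol
Product: 5 4-methoxybenzylidene acetal of 4 (1,3-dioxane, aryl group cis to the C-4 side chain)
Conditions: 4-MeOC6H4CH(OMe)2, PPTS, CH2Cl2, 23 °C
Reagents that add atoms: 4-methoxybenzaldehyde dimethyl acetal, COC(OC)c1ccc(OC)cc1
Why: Thermodynamic acetalisation of the 1,3-diol; the aryl group and the C-4 side chain should both sit equatorial, which fixes the acetal carbon. The acetal protects both hydroxyls during ozonolysis and stores the PMB group for step 5.

Step 3
Reactants: 5 acetal
Product: 7 5-(hydroxymethyl) analogue of 5 (vinyl replaced by CH2OH), via aldehyde 6 (not isolated)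
Conditions: O3, CH2Cl2–MeOH (4:1), −78 °C; then NaBH4, −78 to 0 °C
Reagents that add atoms: ozone, [O-][O+]=O
Why: Ozonolysis with reductive work-up; the α-quaternary aldehyde cannot epimerise. This converts the vinyl arm into the future C-12 oxymethyl group.

Step 4
Reactants: 7 alcohol
Product: 8 tert-butyldiphenylsilyl ether of 7
Conditions: TBDPSCl, imidazole, DMAP (cat.), DMF, 23 °C
Reagents that add atoms: tert-butyl(chloro)diphenylsilane, CC(C)(C)[Si](Cl)(c1ccccc1)c1ccccc1
Why: Standard silylation of a neopentyl primary alcohol; the bulkier silyl group is chosen so that the primary TBS ether can later be removed selectively.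

Step 5
Reactants: 8 acetal
Product: 9 5-[(tert-butyldimethylsilyl)oxy]-2-{[(tert-butyldiphenylsilyl)oxy]methyl}-3-[(4-methoxybenzyl)oxy]-2-methylpentan-1-ol (configuration as in 4)
Conditions: i-Bu2AlH (3 equiv), CH2Cl2, −78 to 0 °C; Rochelle salt
Reagents that add atoms: none
Why: Regioselective reductive opening of the p-methoxybenzylidene acetal: aluminium should coordinate the less hindered primary oxygen and hydride delivery then leaves the PMB ether on the secondary C-10 oxygen and frees the primary alcohol.

Step 6
Reactants: 9 alcohol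
Product: 10 corresponding α-quaternary aldehyde
Conditions: Dess–Martin periodinane, NaHCO3, CH2Cl2, 23 °C
Reagents that add atoms: none
Why: Dess–Martin oxidation under buffered conditions; no α-hydrogen, so the quaternary centre is safe.

Step 7
Reactants: 10 aldehyde
Product: 11 (E)-alkenyl pinacol boronate (CHO replaced by (E)-CH=CH–Bpin)
Conditions: CrCl2 (8 equiv), Cl2CHBpin (2 equiv), LiI (4 equiv), THF, 23 °C
Reagents that add atoms: 2-(dichloromethyl)-4,4,5,5-tetramethyl-1,3,2-dioxaborolane, ClC(Cl)B1OC(C)(C)C(C)(C)O1
Why: Takai–Utimoto olefination in its boryl variant: the geminal dichromium reagent adds to the aldehyde and anti elimination should give the E-alkenylboronate. The alkene geometry later encodes the endo position of the leaving group.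

Step 8
Reactants: 11 bis-silyl ether
Product: 12 primary alcohol (TBS ether cleaved, TBDPS ether retained)
Conditions: CSA (10 mol%), MeOH–CH2Cl2 (1:1), 0 °C
Reagents that add atoms: none
Why: Acid-catalysed methanolysis distinguishes the unhindered primary TBS ether from the neopentyl TBDPS ether; PMB ether and pinacol boronate should survive.

Step 9
Reactants: 12 alcohol
Product: 13 β-(4-methoxybenzyloxy) aldehyde
Conditions: Dess–Martin periodinane, NaHCO3, CH2Cl2, 0 to 23 °C
Reagents that add atoms: none
Why: Buffered Dess–Martin oxidation avoids β-elimination of the PMB ether.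

Step 10
Reactants: 14 3-methylcyclopent-2-en-1-one
Product: 16 trimethyl[(4-methylcyclopenta-1,3-dien-2-yl)oxy]silane, via lithium dienolate 15 (not isolated)
Conditions: LDA, THF, −78 °C; then TMSCl, −78 °C; used cold without purification
Reagents that add atoms: chlorotrimethylsilane, C[Si](C)(C)Cl
Why: Kinetic deprotonation of an enone occurs at the α′ position; O-silylation gives the cross-conjugated silyl dienol ether needed for an α′-selective aldol reaction.

Step 11
Reactants: 13 aldehyde; 16 silyl dienol ether
Product: 17 aldol adduct (C-8 hydroxyl 1,3-anti to the C-10 PMB ether; mixture at the ring α′ carbon)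
Conditions: BF3·OEt2 (1.1 equiv), CH2Cl2, −78 °C
Reagents that add atoms: none
Why: Mukaiyama aldol reaction through an open transition state; with a non-chelating Lewis acid a β-alkoxy aldehyde should give the 1,3-anti carbinol (dipole-minimised Felkin-type attack). The ring α′ centre is erased in step 12.

Step 12
Reactants: 17 aldol adduct
Product: 19 5-methylated β-hydroxy enone (quaternary C-6, methyl anti to the C-8 hydroxyl), via dianion 18 (not isolated)
Conditions: LDA (2.4 equiv), THF, −78 to −40 °C; MeI (5 equiv), DMPU, −78 to −30 °C; AcOH quench at −78 °C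
Reagents that add atoms: iodomethane, CI
Why: Frater–Seebach alkylation: the chelated lithium alkoxide–enolate 18 should be methylated on the face opposite the carbinol side chain. This gives the methyl anti to the hydroxyl, the relationship required between C-6 and C-8.

Step 13
Reactants: 19 β-hydroxy enone
Product: 21 tricyclic norbornene boronate (bridgehead C-2 OSiEt3, endo-Bpin at C-1, C-11 exo on C-7, C-6 methyl syn to C-3=C-4, C-8 OSiEt3), via siloxydiene 20 (not isolated)
Conditions: TESOTf (3 equiv), Et3N (6 equiv), CH2Cl2, −78 to 0 °C; then toluene (0.005 M), BHT, 120 °C, sealed tube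
Reagents that add atoms: triethylsilyl trifluoromethanesulfonate, CC[Si](CC)(CC)OS(=O)(=O)C(F)(F)F
Why: Soft enolisation of the α′-blocked enone should give the endocyclic 1-siloxycyclopentadiene 20, which cannot undergo 1,5-hydrogen shifts because C-6 is quaternary. In the intramolecular Diels–Alder reaction the tether on C-6 allows addition only to the diene face syn to the chain and only with C-11 exo, and the E-alkene then places boron endo. The siloxy/boron "ortho" regiochemistry follows from the large HOMO coefficient at C-5 and the LUMO coefficient at C-7, so C-1, C-2, C-5 and C-7 are all set from C-6.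

Step 14
Reactants: 21 boronate
Product: 22 endo C-1 alcohol
Conditions: NaBO3·4H2O, THF–H2O (1:1), 23 °C
Reagents that add atoms: sodium perborate, [Na+].[O-]OB=O
Why: Oxidation of a secondary alkylboronate proceeds by 1,2-migration from boron to oxygen with retention, so the endo orientation is kept; mild perborate should spare the silyl ethers.

Step 15
Reactants: 22 alcohol
Product: 23 endo C-1 mesylate
Conditions: MsCl (1.5 equiv), Et3N (3 equiv), CH2Cl2, −20 to 0 °C
Reagents that add atoms: methanesulfonyl chloride, CS(=O)(=O)Cl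
Why: Mesylation through sulfene tolerates the hindered secondary alcohol and does not touch the stereocentre.

Step 16
Reactants: 23 mesylate
Product: 25 tricyclic enone diol (bicyclo[3.1.1]hept-3-en-2-one cage of 28 with free C-8 and C-12 hydroxyls and C-10 OPMB), via bridgehead alkoxide 24 (not isolated)
Conditions: TBAF (5 equiv), THF, 0 to 23 °C
Reagents that add atoms: none
Why: Proposed new method: fluoride cleaves the three silyl ethers (in any order) and frees the bridgehead C-2 alkoxide 24; the C-2–C-6 σ-bond, held antiperiplanar (about 155°) to the endo C-1–OMs bond, migrates to C-1 as mesylate leaves and C-2 becomes the ketone conjugated with C-3=C-4. The closest known reaction type is the base-promoted semipinacol rearrangement of 2-sulfonyloxy carbinols, here run in the bornyl-to-pinyl direction of a Wagner–Meerwein shift and driven by carbonyl formation and loss of mesylate. Ring B (C-1, C-6, C-5, C-7) is closed by this suprafacial 1,2-shift rather than by a cyclisation, and ring A arises at the same time by expansion of the five-membered ring that contained C-2 and C-6. C-1 is set by inversion, which is stereospecific because the endo leaving group descends from the E-alkene through the retentive oxidation; C-6 migrates with retention, and C-5, C-7, C-8, C-10 and C-11 are untouched. The selectivity needed is migration of C-6 rather than of the vinylic C-3, and shift rather than elimination, retro-[4+2] cleavage or sulfonyl transfer. It is secured by the cage: the C-2–C-3 bond is gauche (about 50°) to the leaving group, the only β-hydrogen (on C-7) is syn, and the shift is irreversible.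

Step 17
Reactants: 25 diol
Product: 26 C-8, C-12 bis-angelate (C-10 OPMB)
Conditions: angelic acid (6 equiv), 2,4,6-trichlorobenzoyl chloride (6 equiv), Et3N, toluene, 23 °C; then 25, toluene, 80 °C
Reagents that add atoms: angelic acid ((Z)-2-methylbut-2-enoic acid), C/C=C(/C)C(=O)O
Why: Yamaguchi-type esterification through the angelic 2,4,6-trichlorobenzoic mixed anhydride; the alcohol should attack the less hindered angeloyl carbonyl, and leaving out nucleophilic catalysts avoids the conjugate addition–elimination that isomerises Z to E.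

Step 18
Reactants: 26 PMB ether
Product: 27 C-10 alcohol
Conditions: DDQ (1.5 equiv), CH2Cl2–pH 7 buffer (10:1), 0 to 23 °C
Reagents that add atoms: none
Why: Oxidative cleavage of the p-methoxybenzyl ether; the electron-poor enoates and the enone should not be oxidised under buffered conditions.

Step 19
Reactants: 27 alcohol
Product: 28 CNP0364726.1 (target)
Conditions: Ac2O, pyridine, DMAP (5 mol%), CH2Cl2, 23 °C
Reagents that add atoms: acetic anhydride, CC(=O)OC(C)=O
Why: Standard acetylation of the remaining secondary alcohol; with every other hydroxyl already acylated no acyl migration is possible.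

## Compound list

1 | 3-[(tert-butyldimethylsilyl)oxy]propan-1-ol | OCCCO[Si](C)(C)C(C)(C)C | starting material
2 | 2-methyl-2-vinyloxirane (racemic) | CC1(C=C)CO1 | starting material
3 | 3-[(tert-butyldimethylsilyl)oxy]propanal | O=CCCO[Si](C)(C)C(C)(C)C | intermediate (not isolated)
4 | (2R,3R)-5-[(tert-butyldimethylsilyl)oxy]-2-methyl-2-vinylpentane-1,3-diol | CC(C)(C)[Si](C)(C)OCC[C@@H](O)[C@@](C)(CO)C=C | intermediate
5 | 4-methoxybenzylidene acetal of 4 (2-aryl cis to the C-4 side chain) | CC(C)(C)[Si](C)(C)OCC[C@H]1O[C@@H](c2ccc(OC)cc2)OC[C@@]1(C)C=C | intermediate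
6 | 5-formyl analogue of 5 | CC(C)(C)[Si](C)(C)OCC[C@H]1O[C@@H](c2ccc(OC)cc2)OC[C@@]1(C)C=O | intermediate (not isolated)
7 | 5-(hydroxymethyl) analogue of 5 | CC(C)(C)[Si](C)(C)OCC[C@H]1O[C@@H](c2ccc(OC)cc2)OC[C@@]1(C)CO | intermediate
8 | tert-butyldiphenylsilyl ether of 7 | CC(C)(C)[Si](C)(C)OCC[C@H]1O[C@@H](c2ccc(OC)cc2)OC[C@@]1(C)CO[Si](c3ccccc3)(c4ccccc4)C(C)(C)C | intermediate
9 | PMB ether primary alcohol from opening of 8 | CC(C)(C)[Si](C)(C)OCC[C@@H](OCc1ccc(OC)cc1)[C@@](C)(CO)CO[Si](c2ccccc2)(c3ccccc3)C(C)(C)C | intermediate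
10 | α-quaternary aldehyde from 9 | CC(C)(C)[Si](C)(C)OCC[C@@H](OCc1ccc(OC)cc1)[C@@](C)(C=O)CO[Si](c2ccccc2)(c3ccccc3)C(C)(C)C | intermediate
11 | (E)-alkenyl pinacol boronate from 10 | CC(C)(C)[Si](C)(C)OCC[C@@H](OCc1ccc(OC)cc1)[C@@](C)(/C=C/B2OC(C)(C)C(C)(C)O2)CO[Si](c3ccccc3)(c4ccccc4)C(C)(C)C | intermediate
12 | primary alcohol from 11 (TBS removed) | OCC[C@@H](OCc1ccc(OC)cc1)[C@@](C)(/C=C/B2OC(C)(C)C(C)(C)O2)CO[Si](c3ccccc3)(c4ccccc4)C(C)(C)C | intermediate
13 | β-(4-methoxybenzyloxy) aldehyde from 12 | O=CC[C@@H](OCc1ccc(OC)cc1)[C@@](C)(/C=C/B2OC(C)(C)C(C)(C)O2)CO[Si](c3ccccc3)(c4ccccc4)C(C)(C)C | intermediate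
14 | 3-methylcyclopent-2-en-1-one | CC1=CC(=O)CC1 | starting material
15 | lithium 4-methylcyclopenta-1,3-dien-2-olate | [Li+].[O-]C1=CCC(C)=C1 | intermediate (not isolated)
16 | trimethyl[(4-methylcyclopenta-1,3-dien-2-yl)oxy]silane | C[Si](C)(C)OC1=CCC(C)=C1 | intermediate
17 | aldol adduct of 13 and 16 (C-8 OH anti to C-10 OPMB; mixture at ring α′ carbon) | O=C1C=C(C)CC1[C@H](O)C[C@@H](OCc2ccc(OC)cc2)[C@@](C)(/C=C/B3OC(C)(C)C(C)(C)O3)CO[Si](c4ccccc4)(c5ccccc5)C(C)(C)C | intermediate
18 | dilithium alkoxide–enolate of 17 | [Li+].[Li+].[O-]C1=C(CC(C)=C1)[C@H]([O-])C[C@@H](OCc2ccc(OC)cc2)[C@@](C)(/C=C/B3OC(C)(C)C(C)(C)O3)CO[Si](c4ccccc4)(c5ccccc5)C(C)(C)C | intermediate (not isolated)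
19 | methylated β-hydroxy enone (quaternary C-6) | O=C1C=C(C)C[C@@]1(C)[C@H](O)C[C@@H](OCc2ccc(OC)cc2)[C@@](C)(/C=C/B3OC(C)(C)C(C)(C)O3)CO[Si](c4ccccc4)(c5ccccc5)C(C)(C)C | intermediate
20 | 1-(triethylsilyloxy)cyclopentadiene with C-8 triethylsilyl ether | CC[Si](CC)(CC)OC1=CC(C)=C[C@@]1(C)[C@H](O[Si](CC)(CC)CC)C[C@@H](OCc2ccc(OC)cc2)[C@@](C)(/C=C/B3OC(C)(C)C(C)(C)O3)CO[Si](c4ccccc4)(c5ccccc5)C(C)(C)C | intermediate (not isolated)
21 | tricyclic norbornene, endo C-1 pinacol boronate | CC(C)(C)[Si](c4ccccc4)(c5ccccc5)OC[C@]1(C)[C@@H]2[C@@H](B7OC(C)(C)C(C)(C)O7)[C@@]3(O[Si](CC)(CC)CC)C=C(C)[C@@H]2[C@@]3(C)[C@H](O[Si](CC)(CC)CC)C[C@H]1OCc6ccc(OC)cc6 | intermediate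
22 | tricyclic norbornene, endo C-1 alcohol | CC(C)(C)[Si](c4ccccc4)(c5ccccc5)OC[C@]1(C)[C@@H]2[C@@H](O)[C@@]3(O[Si](CC)(CC)CC)C=C(C)[C@@H]2[C@@]3(C)[C@H](O[Si](CC)(CC)CC)C[C@H]1OCc6ccc(OC)cc6 | intermediate
23 | tricyclic norbornene, endo C-1 mesylate | CC(C)(C)[Si](c4ccccc4)(c5ccccc5)OC[C@]1(C)[C@@H]2[C@@H](OS(C)(=O)=O)[C@@]3(O[Si](CC)(CC)CC)C=C(C)[C@@H]2[C@@]3(C)[C@H](O[Si](CC)(CC)CC)C[C@H]1OCc6ccc(OC)cc6 | intermediate
24 | tetrabutylammonium bridgehead (C-2) alkoxide of the desilylated mesylate | CCCC[N+](CCCC)(CCCC)CCCC.OC[C@]1(C)[C@@H]2[C@@H](OS(C)(=O)=O)[C@@]3([O-])C=C(C)[C@@H]2[C@@]3(C)[C@H](O)C[C@H]1OCc4ccc(OC)cc4 | intermediate (not isolated)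
25 | tricyclic enone diol (C-8 OH, C-12 OH, C-10 OPMB) | OC[C@]1(C)[C@@H]2[C@H]3C(=O)C=C(C)[C@@H]2[C@@]3(C)[C@H](O)C[C@H]1OCc4ccc(OC)cc4 | intermediate
26 | C-8, C-12 bis-angelate, C-10 OPMB | C/C=C(/C)C(=O)OC[C@]1(C)[C@@H]2[C@H]3C(=O)C=C(C)[C@@H]2[C@@]3(C)[C@H](OC(=O)/C(C)=C\C)C[C@H]1OCc4ccc(OC)cc4 | intermediate
27 | C-8, C-12 bis-angelate, C-10 alcohol | C/C=C(/C)C(=O)OC[C@]1(C)[C@@H]2[C@H]3C(=O)C=C(C)[C@@H]2[C@@]3(C)[C@H](OC(=O)/C(C)=C\C)C[C@H]1O | intermediate
28 | CNP0364726.1 | C/C=C(/C)C(=O)OC[C@]1(C)[C@@H]2[C@H]3C(=O)C=C(C)[C@@H]2[C@@]3(C)[C@H](OC(=O)/C(C)=C\C)C[C@H]1OC(C)=O | target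

## Step count and least certain steps

Total: 19 steps. Longest linear sequence: 18 steps (steps 1–9 and 11–19); step 10 is the only branch.

Step 16 (key step, Proposed new method). Most likely failure: the bridgehead alkoxide reacts through another channel before the shift (retro-[4+2] cleavage, sulfonyl transfer from the C-1 oxygen to the alkoxide), or the strain-building shift is too slow and desilylated material decomposes. Fallback by known chemistry (anionic fragmentation and recombination instead of a concerted shift), setting out from 23: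
- HF·pyridine removes both triethylsilyl groups and gives diol F1.
- Dess–Martin oxidation of the only oxidisable hydroxyl (C-8) gives β-hydroxy ketone F2.
- LiHMDS (toluene–THF, −78 to 0 °C) triggers retro-aldol cleavage of the C-2–C-6 bond; the C-6 enolate then closes ring B by intramolecular C-alkylation at C-1 with loss of mesylate, the classical enolate-alkylation route to such cyclobutanes, and gives diketone F3. The lithium counter-ion and the non-polar medium favour C- over O-alkylation.
- DDQ gives hydroxy ketone F4.
- Evans–Tishchenko reduction (acetaldehyde, SmI2 cat., THF, −10 °C) gives acetate F5, with the 1,3-anti C-8 alcohol and the C-10 acetate in place.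
- TBAF/AcOH gives diol acetate F6, and the acylation of step 17 applied to it gives 28, where the fallback rejoins the route.

Step 13. Most likely failure: slow cycloaddition of the weakly activated alkenylboronate, so that the siloxydiene dimerises or hydrolyses, or silylation at the exocyclic methyl gives the wrong diene isomer. Fallback with a strongly activated dienophile and a different leaving group, setting out from 19:
- ipso-Nitrodeboronation of the alkenylboronate gives nitroalkene F7.
- TESOTf/Et3N gives siloxydiene F8, which should cyclise at or below room temperature with the same tether control and ortho regiochemistry to nitro adduct F9 (endo nitro group).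
- Zinc in acetic acid gives amine F10.
- NaNO2 in aqueous acetic acid forms the diazonium ion, whose departure with the same antiperiplanar C-6 shift (Tiffeneau–Demjanov-type semipinacol deamination) gives silylated enone F11.
- TBAF gives 25, where the fallback rejoins the route.

Step 12. Most likely failure: deprotonation at the γ-position instead of the α′-methine, retro-aldol cleavage of the dianion, or poor facial discrimination in the methylation. Fallback that sets the quaternary centre by catalyst control and builds the ring afterwards, setting out from 13: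
- The iridium-catalysed tert-(hydroxy)prenylation of step 1, run at the aldehyde level (isoprene monoxide, 2-propanol as reductant, same ligand antipode), gives diol F12, with C-6 and C-8 set together.
- TEMPO/PhI(OAc)2 oxidises the primary alcohol to hydroxy aldehyde F13.
- TESOTf/2,6-lutidine gives silyl ether F14.
- Methallyl bromide and indium powder (In) add to the aldehyde and give homoallylic alcohol F15.
- Ring-closing metathesis (second-generation Grubbs catalyst) gives cyclopentenol F16.
- Dess–Martin oxidation gives the β,γ-unsaturated enone F17, whose only enolisation (TESOTf/Et3N) leads to 20, where the fallback rejoins the route.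

Step 17. Most likely failure: Z to E isomerisation during the slow acylation of the hindered C-8 alcohol, or incomplete acylation. Fallback that builds the Z-alkenes on the esters instead of transferring them, setting out from 25: esterification with 2-[bis(2,2,2-trifluoroethoxy)phosphoryl]propanoic acid (DCC, DMAP) gives bis-phosphonate F18, and Still–Gennari olefination with acetaldehyde (KHMDS, 18-crown-6, THF, −78 °C) gives 26, where the fallback rejoins the route.

## Further compounds

F1 | step 16 | norbornene mesylate with free C-2 and C-8 hydroxyls | CC(C)(C)[Si](c4ccccc4)(c5ccccc5)OC[C@]1(C)[C@@H]2[C@@H](OS(C)(=O)=O)[C@@]3(O)C=C(C)[C@@H]2[C@@]3(C)[C@H](O)C[C@H]1OCc6ccc(OC)cc6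
F2 | step 16 | C-8 ketone of F1 (β-hydroxy ketone) | CC(C)(C)[Si](c4ccccc4)(c5ccccc5)OC[C@]1(C)[C@@H]2[C@@H](OS(C)(=O)=O)[C@@]3(O)C=C(C)[C@@H]2[C@@]3(C)C(=O)C[C@H]1OCc6ccc(OC)cc6
F3 | step 16 | tricyclic enone with C-8 ketone, C-10 OPMB, C-12 OTBDPS | CC(C)(C)[Si](c4ccccc4)(c5ccccc5)OC[C@]1(C)[C@@H]2[C@H]3C(=O)C=C(C)[C@@H]2[C@@]3(C)C(=O)C[C@H]1OCc6ccc(OC)cc6
F4 | step 16 | C-10 alcohol of F3 | CC(C)(C)[Si](c4ccccc4)(c5ccccc5)OC[C@]1(C)[C@@H]2[C@H]3C(=O)C=C(C)[C@@H]2[C@@]3(C)C(=O)C[C@H]1O
F5 | step 16 | C-10 acetate, C-8 alcohol, C-12 OTBDPS | CC(C)(C)[Si](c4ccccc4)(c5ccccc5)OC[C@]1(C)[C@@H]2[C@H]3C(=O)C=C(C)[C@@H]2[C@@]3(C)[C@H](O)C[C@H]1OC(C)=O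
F6 | step 16 | C-10 acetate, C-8 and C-12 diol | OC[C@]1(C)[C@@H]2[C@H]3C(=O)C=C(C)[C@@H]2[C@@]3(C)[C@H](O)C[C@H]1OC(C)=O
F7 | step 13 | (E)-nitroalkene analogue of 19 | O=C1C=C(C)C[C@@]1(C)[C@H](O)C[C@@H](OCc2ccc(OC)cc2)[C@@](C)(/C=C/[N+](=O)[O-])CO[Si](c4ccccc4)(c5ccccc5)C(C)(C)C
F8 | step 13 | siloxydiene with nitroalkene dienophile | CC[Si](CC)(CC)OC1=CC(C)=C[C@@]1(C)[C@H](O[Si](CC)(CC)CC)C[C@@H](OCc2ccc(OC)cc2)[C@@](C)(/C=C/[N+](=O)[O-])CO[Si](c4ccccc4)(c5ccccc5)C(C)(C)C
F9 | step 13 | tricyclic norbornene, endo C-1 nitro | CC(C)(C)[Si](c4ccccc4)(c5ccccc5)OC[C@]1(C)[C@@H]2[C@@H]([N+](=O)[O-])[C@@]3(O[Si](CC)(CC)CC)C=C(C)[C@@H]2[C@@]3(C)[C@H](O[Si](CC)(CC)CC)C[C@H]1OCc6ccc(OC)cc6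
F10 | step 13 | tricyclic norbornene, endo C-1 amine | CC(C)(C)[Si](c4ccccc4)(c5ccccc5)OC[C@]1(C)[C@@H]2[C@@H](N)[C@@]3(O[Si](CC)(CC)CC)C=C(C)[C@@H]2[C@@]3(C)[C@H](O[Si](CC)(CC)CC)C[C@H]1OCc6ccc(OC)cc6
F11 | step 13 | tricyclic enone with C-8 OSiEt3, C-10 OPMB, C-12 OTBDPS | CC(C)(C)[Si](c4ccccc4)(c5ccccc5)OC[C@]1(C)[C@@H]2[C@H]3C(=O)C=C(C)[C@@H]2[C@@]3(C)[C@H](O[Si](CC)(CC)CC)C[C@H]1OCc6ccc(OC)cc6
F12 | step 12 | tert-(hydroxy)prenylation diol from 13 | C=C[C@](C)(CO)[C@H](O)C[C@@H](OCc1ccc(OC)cc1)[C@@](C)(/C=C/B2OC(C)(C)C(C)(C)O2)CO[Si](c3ccccc3)(c4ccccc4)C(C)(C)C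
F13 | step 12 | hydroxy aldehyde from F12 | C=C[C@](C)(C=O)[C@H](O)C[C@@H](OCc1ccc(OC)cc1)[C@@](C)(/C=C/B2OC(C)(C)C(C)(C)O2)CO[Si](c3ccccc3)(c4ccccc4)C(C)(C)C
F14 | step 12 | triethylsilyl ether of F13 | C=C[C@](C)(C=O)[C@H](O[Si](CC)(CC)CC)C[C@@H](OCc1ccc(OC)cc1)[C@@](C)(/C=C/B2OC(C)(C)C(C)(C)O2)CO[Si](c3ccccc3)(c4ccccc4)C(C)(C)C
F15 | step 12 | methallyl adduct of F14 (carbinol epimers) | C=C[C@](C)(C(O)CC(C)=C)[C@H](O[Si](CC)(CC)CC)C[C@@H](OCc1ccc(OC)cc1)[C@@](C)(/C=C/B2OC(C)(C)C(C)(C)O2)CO[Si](c3ccccc3)(c4ccccc4)C(C)(C)C
F16 | step 12 | cyclopentenol from ring-closing metathesis | OC1CC(C)=C[C@@]1(C)[C@H](O[Si](CC)(CC)CC)C[C@@H](OCc2ccc(OC)cc2)[C@@](C)(/C=C/B3OC(C)(C)C(C)(C)O3)CO[Si](c4ccccc4)(c5ccccc5)C(C)(C)C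
F17 | step 12 | β,γ-unsaturated cyclopentenone | O=C1CC(C)=C[C@@]1(C)[C@H](O[Si](CC)(CC)CC)C[C@@H](OCc2ccc(OC)cc2)[C@@](C)(/C=C/B3OC(C)(C)C(C)(C)O3)CO[Si](c4ccccc4)(c5ccccc5)C(C)(C)C
F18 | step 17 | C-8, C-12 bis[2-(bis(2,2,2-trifluoroethoxy)phosphoryl)propanoate] of 25 | CC(C(=O)OC[C@]1(C)[C@@H]2[C@H]3C(=O)C=C(C)[C@@H]2[C@@]3(C)[C@H](OC(=O)C(C)P(=O)(OCC(F)(F)F)OCC(F)(F)F)C[C@H]1OCc4ccc(OC)cc4)P(=O)(OCC(F)(F)F)OCC(F)(F)F
A1 | alternative 1 | eleven-membered (E,Z,E)-trienone triester | C/C=C(/C)C(=O)OC[C@]1(C)/C=C/C(C)=C\C(=O)/C=C(C)/[C@H](OC(=O)/C(C)=C\C)C[C@H]1OC(C)=O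
A2 | alternative 2 | hydrobenzocycloheptenone with C-7 mesylate | OC[C@]1(C)[C@@H](OS(C)(=O)=O)[C@@H]2C(C)=CC(=O)C[C@]2(C)[C@H](O)C[C@H]1OCc3ccc(OC)cc3
A3 | alternative 3 | bridged pyrrolidine with NH between C-1 and C-6 | OC[C@]1(C)[C@@H]2[C@H](N3)C(=O)C=C(C)[C@@H]2[C@@]3(C)[C@H](O)C[C@H]1OCc4ccc(OC)cc4
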